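**Plan**

- Feature: the C4–O–C5 oxirane ring lies next to the lactone oxygen on C6, so C4, C5 and C6 carry three contiguous C–O bonds. This array is the product side of the Payne equilibrium of a cis-5,6-epoxy-4-ol, and the C12 ester 1,4 to O6 can capture it as the γ-lactone ring (C6, C7, C11, C12, O).
- Cuts, in retrosynthetic order: C8 ester and silyl ethers; O4–C5 and O6–C12 (oxirane and lactone rings, one step); the 5,6-oxirane; C5=C6 (ten-membered ring); C7–C8; C9–C10; C1=C10.
- Forward: (R)-linalool supplies C1–C5 and C15. A Wittig reaction builds the C1=C10 iodoenoate, which is joined to (S)-glyceraldehyde acetonide (C8, C9). The derived C8 aldehyde takes C6, C7 and C11–C13 from a bromide made from acrolein and methyl acrylate. Ring-closing metathesis forms the ten-membered ring, directed epoxidation the 5,6-oxirane, and the base cascade the 4,5-oxirane and the lactone; the epoxy acid from tiglic acid is attached last.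
- Stereochemistry: C4 from linalool; C9 by Felkin–Anh addition beside the dioxolane; C8 and C7 by Felkin–Anh, chair-controlled indium allylation; C5 and C6 by hydroxyl-directed epoxidation of the Z olefin, C5 being inverted in the key step; the side-chain oxirane by Sharpless epoxidation.

Key step: step 13

Remark: all intermediates carry the germacranolide atom numbers of the target (C1–C10 ring, C11–C13 lactone arm, C14 ester carbon on C10, C15 methyl on C4), and (S)-glyceraldehyde acetonide is taken as a purchasable aldehyde.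

**Route**

Step 1
Reactants: 1 (R)-(−)-linalool
Product: 2 linalool trimethylsilyl ether
Conditions: TMSCl, imidazole, DMF, 0 °C → rt
Reagents that add atoms: chlorotrimethylsilane C[Si](C)(C)Cl
Why: Silyl ether formation caps the tertiary alcohol so that ozonolysis gives a free aldehyde instead of a five-membered lactol, and the group falls off by itself in the acidic step 6.

Step 2
Reactants: 2 linalool trimethylsilyl ether
Product: 4 (4R)-4-methyl-4-[(trimethylsilyl)oxy]hex-5-enal, via secondary ozonide 3 (not isolated)
Conditions: O3, CH2Cl2, −78 °C (Sudan Red 7B end-point); then PPh3, −78 °C → rt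
Reagents that add atoms: ozone [O-][O+]=O
Why: Ozonolysis with reductive work-up: the trisubstituted C=C is far more electron-rich than the vinyl group on the quaternary carbon, so ozone dosed to an indicator end-point cleaves only the former and the ozonide is reduced to the C1 aldehyde.

Step 3
Reactants: 4 (4R)-4-methyl-4-[(trimethylsilyl)oxy]hex-5-enal
Product: 5 (Z)-α-iodoenoate
Conditions: Ph3P=CHCO2Me, NIS, CH2Cl2, −20 °C; then 4, −20 °C → rt
Reagents that add atoms: methyl (triphenylphosphoranylidene)acetate COC(=O)C=P(c1ccccc1)(c1ccccc1)c1ccccc1; N-iodosuccinimide O=C1CCC(=O)N1I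
Why: Wittig olefination with an α-iodinated stabilised ylide (made in the flask from the parent ylide and NIS) places the alkyl chain trans to the ester, which puts iodine cis to C2 and so fixes the ring-cis C1=C10 geometry of the target.

Step 4
Reactants: 5 (Z)-α-iodoenoate; 6 (S)-2,3-O-isopropylideneglyceraldehyde
Product: 7 C9 carbinol (1,2-anti to the dioxolane oxygen)
Conditions: CrCl2, NiCl2 (cat.), DMSO, rt
Reagents that add atoms: none
Why: Nozaki–Hiyama–Kishi coupling: the alkenyl iodide is converted with retention of geometry into an alkenylchromium species that adds to the aldehyde anti to the dioxolane C–O bond (polar Felkin–Anh model), which should set C9 as R while ester, silyl ether and vinyl group are tolerated.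

Step 5
Reactants: 7 C9 carbinol
Product: 8 C9 tert-butyldimethylsilyl ether
Conditions: TBSCl, imidazole, DMF, rt
Reagents that add atoms: tert-butyldimethylsilyl chloride CC(C)(C)[Si](C)(C)Cl
Why: Silylation of the secondary allylic alcohol gives the bulky, non-chelating silyl ether at C9 that the Felkin–Anh-controlled allylation of step 9 needs, and it is the last group to be removed.

Step 6
Reactants: 8 C9 tert-butyldimethylsilyl ether
Product: 9 C8 aldehyde with free C4 hydroxyl
Conditions: H5IO6, EtOAc, 0 °C → rt
Reagents that add atoms: none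
Why: Periodic acid hydrolyses the terminal acetonide and cleaves the resulting glycol in one operation (glycol cleavage); the TBS ether survives, the acid-labile TMS ether is lost, and the dioxolane stereocentre, having set C9, becomes the C8 aldehyde carbon.

Step 7
Reactants: 10 acrolein; 11 methyl acrylate
Product: 12 methyl 3-hydroxy-2-methylidenepent-4-enoate (racemic)
Conditions: DABCO (cat.), 1,4-dioxane–H2O, rt
Reagents that add atoms: none
Why: Morita–Baylis–Hillman reaction: DABCO adds to methyl acrylate and the resulting enolate attacks the aldehyde carbon of acrolein in 1,2-fashion; the new stereocentre is left racemic because it is erased in step 8.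

Step 8
Reactants: 12 methyl 3-hydroxy-2-methylidenepent-4-enoate
Product: 13 methyl (2Z)-2-(bromomethyl)penta-2,4-dienoate
Conditions: NBS, Me2S, CH2Cl2, 0 °C → rt
Reagents that add atoms: N-bromosuccinimide O=C1CCC(=O)N1Br
Why: Bromination of the allylic alcohol with allylic transposition (Corey–Kim-type NBS/Me2S activation, SN2′ attack of bromide) gives the conjugated primary bromide with the vinyl group cis to CH2Br, the usual outcome for Morita–Baylis–Hillman alcohols of acrylate esters.

Step 9
Reactants: 9 C8 aldehyde; 13 methyl (2Z)-2-(bromomethyl)penta-2,4-dienoate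
Product: 14 open-chain C8 alcohol carrying the C7 vinyl group and the acrylate arm
Conditions: In powder, THF–H2O (1:1), rt
Reagents that add atoms: none
Why: Indium-mediated Barbier allylation: the 2-carbomethoxypentadienylindium reacts through its central (γ) carbon in a six-membered chair transition state with the vinyl group (cis to CH2In) axial, which gives the 7,8-syn relationship, and it attacks the aldehyde face anti to the non-chelating C9 silyloxy group (Felkin–Anh), which gives 8,9-anti; C7 (R) and C8 (S) are thus set together.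

Step 10
Reactants: 14 open-chain C8 alcohol
Product: 15 C8 triethylsilyl ether
Conditions: TESCl, imidazole, DMF, 0 °C
Reagents that add atoms: chlorotriethylsilane CC[Si](CC)(CC)Cl
Why: Selective silylation of the secondary C8 hydroxyl in the presence of the tertiary C4 hydroxyl stops O8 from lactonising onto C12 or C14 and from competing with O6 in the key step, and TES can later be removed without loss of TBS.

Step 11
Reactants: 15 C8 triethylsilyl ether
Product: 16 (5Z)-cyclodecadienol
Conditions: second-generation Hoveyda–Grubbs catalyst (10 mol %), toluene (1 mM), 80 °C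
Reagents that add atoms: none
Why: Ring-closing metathesis between the two monosubstituted vinyl groups (the acrylate and the trisubstituted enoate are poor metathesis partners); the ring-cis C1=C10 enoate acts as a turn, the product is a cis,cis-cyclodeca-1,6-diene, the least strained ten-membered diene frame, and reversible metathesis at 80 °C should therefore favour the Z olefin.

Step 12
Reactants: 16 (5Z)-cyclodecadienol
Product: 17 cis-5,6-epoxy-4-ol
Conditions: VO(acac)2 (cat.), t-BuOOH, CH2Cl2, 0 °C → rt
Reagents that add atoms: tert-butyl hydroperoxide CC(C)(C)OO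
Why: Hydroxyl-directed vanadium-catalysed epoxidation: only the C5=C6 olefin is allylic to a free hydroxyl and electron-rich, and the vanadate ester at O4 delivers oxygen to the ring face that carries O4 (methyl in the olefin plane pointing outward, C3 on the opposite face, minimal 1,3-allylic strain), which gives the cis-epoxy alcohol with C5 and C6 both S, as is usual for Z-allylic alcohols in medium rings.

Step 13
Reactants: 17 cis-5,6-epoxy-4-ol
Product: 19 4,5-epoxy-6,12-lactone bearing 8-OTES/9-OTBS, via C6 alkoxide 18 (not isolated)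
Conditions: KOt-Bu (0.2 equiv), THF, −20 → 0 °C
Reagents that add atoms: none
Why: Catalytic tert-butoxide turns the C4 tertiary alcohol into its alkoxide, which attacks C5 from the rear of the C5–O bond of the 5,6-oxirane (3-exo-tet) and so closes the 4,5-oxirane with inversion at C5 while O6 is set free as a secondary alkoxide; this is a Payne rearrangement. The O6 alkoxide lies 1,4 to the C12 ester carbonyl and closes the γ-lactone by 5-exo-trig acyl substitution with loss of methoxide (the known capture of a Payne alkoxide by an internal ester), and the methoxide deprotonates the next molecule of 17, so the base is needed only in catalytic amount. The single stereocentre that changes is C5 (S to R), fixed by the SN2 geometry, whereas C4 (from linalool) and C6 (from step 12) are retained, so the cis-5,6-oxirane becomes the trans-4,5-oxirane and the lactone is trans-fused. The equilibrium should favour the trisubstituted oxirane and the secondary alkoxide, and lactonisation removes that alkoxide for good. The step needs capture by O6 and not by O4 or O8: a five-membered lactone from O6 competes only with a seven-membered one from O4, O8 is silylated, and the reversible 5-exo oxa-Michael addition of O4 to C1 is emptied through the same lactonisation.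

Step 14
Reactants: 19 4,5-epoxy-6,12-lactone bearing 8-OTES/9-OTBS
Product: 20 C8 alcohol
Conditions: HF·pyridine, pyridine, THF, 0 °C
Reagents that add atoms: none
Why: Selective desilylation: buffered HF·pyridine cleaves the triethylsilyl ether much faster than the tert-butyldimethylsilyl ether and leaves oxirane, lactone and enoates alone, which frees O8 alone for acylation.

Step 15
Reactants: 21 tiglic acid
Product: 22 (2E)-2-methylbut-2-en-1-ol
Conditions: LiAlH4, Et2O, 0 °C → rt
Reagents that add atoms: none
Why: Hydride reduction of the conjugated acid with LiAlH4 gives the allylic alcohol without touching the E olefin.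

Step 16
Reactants: 22 (2E)-2-methylbut-2-en-1-ol
Product: 23 [(2R,3R)-2,3-dimethyloxiran-2-yl]methanol
Conditions: Ti(OiPr)4 (cat.), D-(−)-diisopropyl tartrate (cat.), t-BuOOH, 4 Å MS, CH2Cl2, −20 °C
Reagents that add atoms: tert-butyl hydroperoxide CC(C)(C)OO
Why: Sharpless asymmetric epoxidation: with the D-(−)-tartrate ligand the titanium-bound hydroperoxide adds oxygen to the face of the E-allylic alcohol that leads to the (2R,3R)-epoxy alcohol, the two methyl groups staying cis.

Step 17
Reactants: 23 [(2R,3R)-2,3-dimethyloxiran-2-yl]methanol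
Product: 24 (2S,3R)-2,3-dimethyloxirane-2-carboxylic acid
Conditions: TEMPO (cat.), PhI(OAc)2, MeCN–H2O, rt
Reagents that add atoms: water O
Why: TEMPO/PhI(OAc)2 oxidation of the primary alcohol through the aldehyde hydrate to the carboxylic acid under near-neutral conditions keeps the oxirane intact; the descriptor at C2 changes from R to S only because the priorities change.

Step 18
Reactants: 20 C8 alcohol; 24 (2S,3R)-2,3-dimethyloxirane-2-carboxylic acid
Product: 26 C9-TBS ether of the target, via mixed anhydride 25 (not isolated)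
Conditions: 2,4,6-trichlorobenzoyl chloride, Et3N, THF, 0 °C; then 20, DMAP, toluene, rt
Reagents that add atoms: none
Why: Yamaguchi esterification: the hindered α-quaternary glycidic acid is activated as the mixed anhydride and transferred by DMAP to the only free hydroxyl (O8) under conditions mild enough not to move the neighbouring silyl group or open the oxiranes.

Step 19
Reactants: 26 C9-TBS ether of the target
Product: 27 target CNP0262846.1
Conditions: HF·pyridine, THF, 0 °C → rt
Reagents that add atoms: none
Why: Fluoride-mediated desilylation removes the C9 TBS ether under mildly acidic conditions, which avoids base-induced acyl migration from O8 to O9, translactonisation and conjugate addition to the α-methylene lactone.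

**Compound list**

1 | (R)-(−)-linalool, (3R)-3,7-dimethylocta-1,6-dien-3-ol | CC(C)=CCC[C@@](C)(O)C=C | starting material
2 | trimethyl{[(3R)-3,7-dimethylocta-1,6-dien-3-yl]oxy}silane | CC(C)=CCC[C@@](C)(O[Si](C)(C)C)C=C | intermediate
3 | 3,3-dimethyl-5-{(3R)-3-methyl-3-[(trimethylsilyl)oxy]pent-4-en-1-yl}-1,2,4-trioxolane (secondary ozonide, both configurations at the ring CH) | CC1(C)OOC(CC[C@@](C)(O[Si](C)(C)C)C=C)O1 | intermediate
4 | (4R)-4-methyl-4-[(trimethylsilyl)oxy]hex-5-enal | O=CCC[C@@](C)(O[Si](C)(C)C)C=C | intermediate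
5 | methyl (2Z,6R)-2-iodo-6-methyl-6-[(trimethylsilyl)oxy]octa-2,7-dienoate | COC(=O)/C(I)=C/CC[C@@](C)(O[Si](C)(C)C)C=C | intermediate
6 | (S)-2,3-O-isopropylideneglyceraldehyde, (4S)-2,2-dimethyl-1,3-dioxolane-4-carbaldehyde | O=C[C@@H]1COC(C)(C)O1 | starting material
7 | methyl (2E,6R)-2-{(R)-[(4S)-2,2-dimethyl-1,3-dioxolan-4-yl](hydroxy)methyl}-6-methyl-6-[(trimethylsilyl)oxy]octa-2,7-dienoate | CC1(C)OC[C@H](O1)[C@H](O)/C(C(=O)OC)=C\CC[C@@](C)(O[Si](C)(C)C)C=C | intermediate
8 | methyl (2E,6R)-2-{(R)-[(tert-butyldimethylsilyl)oxy][(4S)-2,2-dimethyl-1,3-dioxolan-4-yl]methyl}-6-methyl-6-[(trimethylsilyl)oxy]octa-2,7-dienoate | CC1(C)OC[C@H](O1)[C@H](O[Si](C)(C)C(C)(C)C)/C(C(=O)OC)=C\CC[C@@](C)(O[Si](C)(C)C)C=C | intermediate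
9 | methyl (2E,6R)-2-{(1R)-1-[(tert-butyldimethylsilyl)oxy]-2-oxoethyl}-6-hydroxy-6-methylocta-2,7-dienoate | O=C[C@H](O[Si](C)(C)C(C)(C)C)/C(C(=O)OC)=C\CC[C@@](C)(O)C=C | intermediate
10 | acrolein | C=CC=O | starting material
11 | methyl acrylate | C=CC(=O)OC | starting material
12 | methyl 3-hydroxy-2-methylidenepent-4-enoate (racemic) | C=CC(O)C(=C)C(=O)OC | intermediate
13 | methyl (2Z)-2-(bromomethyl)penta-2,4-dienoate | COC(=O)/C(CBr)=C/C=C | intermediate
14 | dimethyl (2E,3R,4S,5R)-3-[(tert-butyldimethylsilyl)oxy]-5-ethenyl-4-hydroxy-2-[(4R)-4-hydroxy-4-methylhex-5-en-1-ylidene]-6-methylideneheptanedioate | C=C[C@H](C(=C)C(=O)OC)[C@H](O)[C@H](O[Si](C)(C)C(C)(C)C)/C(C(=O)OC)=C\CC[C@@](C)(O)C=C | intermediate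
15 | dimethyl (2E,3R,4S,5R)-3-[(tert-butyldimethylsilyl)oxy]-5-ethenyl-2-[(4R)-4-hydroxy-4-methylhex-5-en-1-ylidene]-6-methylidene-4-[(triethylsilyl)oxy]heptanedioate | C=C[C@H](C(=C)C(=O)OC)[C@H](O[Si](CC)(CC)CC)[C@H](O[Si](C)(C)C(C)(C)C)/C(C(=O)OC)=C\CC[C@@](C)(O)C=C | intermediate
16 | dimethyl (1(10)E,4R,5Z,7R,8S,9R)-9-[(tert-butyldimethylsilyl)oxy]-4-hydroxy-8-[(triethylsilyl)oxy]germacra-1(10),5,11(13)-triene-12,14-dioate | C[C@]1(O)/C=C\[C@H](C(=C)C(=O)OC)[C@H](O[Si](CC)(CC)CC)[C@H](O[Si](C)(C)C(C)(C)C)/C(C(=O)OC)=C\CC1 | intermediate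
17 | dimethyl (1(10)E,4R,5S,6S,7S,8S,9R)-9-[(tert-butyldimethylsilyl)oxy]-5,6-epoxy-4-hydroxy-8-[(triethylsilyl)oxy]germacra-1(10),11(13)-diene-12,14-dioate | O1[C@H]2[C@H](C(=C)C(=O)OC)[C@H](O[Si](CC)(CC)CC)[C@H](O[Si](C)(C)C(C)(C)C)/C(C(=O)OC)=C\CC[C@@](C)(O)[C@@H]12 | intermediate
18 | C6 alkoxide of dimethyl (1(10)E,4R,5R,6S,7S,8S,9R)-9-[(tert-butyldimethylsilyl)oxy]-4,5-epoxy-6-hydroxy-8-[(triethylsilyl)oxy]germacra-1(10),11(13)-diene-12,14-dioate | [O-][C@H]1[C@H](C(=C)C(=O)OC)[C@H](O[Si](CC)(CC)CC)[C@H](O[Si](C)(C)C(C)(C)C)/C(C(=O)OC)=C\CC[C@@]2(C)O[C@H]12 | intermediate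
19 | methyl (1(10)E,4R,5R,6S,7S,8S,9R)-9-[(tert-butyldimethylsilyl)oxy]-4,5-epoxy-8-[(triethylsilyl)oxy]germacra-1(10),11(13)-dien-12,6-olid-14-oate | C=C1C(=O)O[C@H]2[C@H]1[C@H](O[Si](CC)(CC)CC)[C@H](O[Si](C)(C)C(C)(C)C)/C(C(=O)OC)=C\CC[C@@]1(C)O[C@H]21 | intermediate
20 | methyl (1(10)E,4R,5R,6S,7R,8S,9R)-9-[(tert-butyldimethylsilyl)oxy]-4,5-epoxy-8-hydroxygermacra-1(10),11(13)-dien-12,6-olid-14-oate | C=C1C(=O)O[C@H]2[C@H]1[C@H](O)[C@H](O[Si](C)(C)C(C)(C)C)/C(C(=O)OC)=C\CC[C@@]1(C)O[C@H]21 | intermediate
21 | tiglic acid, (2E)-2-methylbut-2-enoic acid | C/C=C(\C)C(=O)O | starting material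
22 | (2E)-2-methylbut-2-en-1-ol | C/C=C(\C)CO | intermediate
23 | [(2R,3R)-2,3-dimethyloxiran-2-yl]methanol | OC[C@@]1(C)O[C@@H]1C | intermediate
24 | (2S,3R)-2,3-dimethyloxirane-2-carboxylic acid | OC(=O)[C@@]1(C)O[C@@H]1C | intermediate
25 | (2S,3R)-2,3-dimethyloxirane-2-carboxylic 2,4,6-trichlorobenzoic anhydride | O=C(OC(=O)c1c(Cl)cc(Cl)cc1Cl)[C@@]1(C)O[C@@H]1C | intermediate
26 | methyl (1(10)E,4R,5R,6S,7S,8S,9R)-9-[(tert-butyldimethylsilyl)oxy]-8-{[(2S,3R)-2,3-dimethyloxirane-2-carbonyl]oxy}-4,5-epoxygermacra-1(10),11(13)-dien-12,6-olid-14-oate | C=C1C(=O)O[C@H]2[C@H]1[C@H](OC(=O)[C@@]1(C)O[C@@H]1C)[C@H](O[Si](C)(C)C(C)(C)C)/C(C(=O)OC)=C\CC[C@@]1(C)O[C@H]21 | intermediate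
27 | methyl (1(10)E,4R,5R,6S,7R,8S,9R)-8-{[(2S,3R)-2,3-dimethyloxirane-2-carbonyl]oxy}-4,5-epoxy-9-hydroxygermacra-1(10),11(13)-dien-12,6-olid-14-oate (CNP0262846.1) | C=C1C(=O)O[C@H]2[C@H]1[C@H](OC(=O)[C@@]1(C)O[C@@H]1C)[C@H](O)/C(C(=O)OC)=C\CC[C@@]1(C)O[C@H]21 | target

**Counts and risks**

Total step count: 19. Longest linear sequence: 14 steps (steps 1–6, 9–14, 18, 19) from (R)-linalool.

Steps most likely to fail:

1. Step 11 (ring-closing metathesis). The open-chain diene has no constraint between its two vinyl groups, so oligomerisation or closure to the E olefin may compete. The ruthenium carbene formed at C6 may also be held as a chelate by the C12 ester carbonyl. The fallback sets out from 14 and comes back at 20. Brief exposure of 14 to catalytic camphorsulfonic acid in CH2Cl2 should close O8 onto the less hindered acrylate ester and give the cis-fused α-methylene-γ-butyrolactone F1, which ties C7 and C8 into a five-membered ring, turns the two chains toward each other and removes the chelating ester. Metathesis of F1 under the conditions of step 11 should then give the lactone-fused (5Z)-cyclodecadienol F2. VO(acac)2/t-BuOOH as in step 12 should give the cis-epoxy alcohol F3. Catalytic KOt-Bu in THF/t-BuOH should trigger the same oxirane shift, now followed by transfer of the C12 acyl group from O8 to the freed O6 (8,12- to 6,12-lactone), which reaches 20 directly and makes steps 10 and 14 unnecessary. The position of that lactone-to-lactone equilibrium is not known for this ring and is the weak point of the fallback.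

2. Step 13 (oxirane shift and lactone capture). The C4 alkoxide may add to C1 of the enoate (5-exo oxa-Michael) faster than it opens the oxirane, or the triethylsilyl group may move from O8 to the O6 alkoxide before lactonisation and so open the way to the wrong lactone. The fallback sets out from 16 and comes back at 19, with the two events done stepwise. Hydroxyl-directed syn-dihydroxylation with OsO4/TMEDA (CH2Cl2, −78 °C; aqueous Na2SO3) should add both oxygens to the ring face that carries O4 and give the 4,5,6-triol F4. Catalytic camphorsulfonic acid should close O6 onto C12 and give the 4,5-dihydroxy-6,12-lactone F5. MsCl/Et3N should sulfonylate only the secondary C5 hydroxyl and give the C5 mesylate F6. DBU in toluene then lets O4 displace the mesylate with inversion at C5, which is the same stereochemical outcome as the cascade and gives 19.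

3. Step 9 (indium allylation). Facial selectivity at C8 may be low (Felkin–Anh against chelate pathways), the fluxional allylindium may lose the syn relationship through isomerisation, or it may react through the terminal carbon of the pentadienyl unit. The fallback sets out from 13 (with 9) and comes back at 14, using a configurationally defined boron reagent. Pd2(dba)3-catalysed borylation of 13 with B2pin2 should give the allylboronate F7 with the vinyl group still cis to CH2B. Thermal allylboration of 9 with F7 (toluene, 50 °C, aqueous work-up) proceeds through a closed chair transition state, in which a Z-γ-substituted allylboronate and an α-silyloxy aldehyde reinforce each other toward the 7,8-syn, 8,9-anti product 14.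

Further compounds
F1 | step 11 | methyl (2E,6R)-2-{(R)-[(tert-butyldimethylsilyl)oxy][(2S,3R)-3-ethenyl-4-methylidene-5-oxooxolan-2-yl]methyl}-6-hydroxy-6-methylocta-2,7-dienoate | C=C1C(=O)O[C@@H]([C@@H]1C=C)[C@H](O[Si](C)(C)C(C)(C)C)/C(C(=O)OC)=C\CC[C@@](C)(O)C=C
F2 | step 11 | methyl (1(10)E,4R,5Z,7R,8S,9R)-9-[(tert-butyldimethylsilyl)oxy]-4-hydroxygermacra-1(10),5,11(13)-trien-12,8-olid-14-oate | C[C@]1(O)/C=C\[C@H]2[C@H](OC(=O)C2=C)[C@H](O[Si](C)(C)C(C)(C)C)/C(C(=O)OC)=C\CC1
F3 | step 11 | methyl (1(10)E,4R,5S,6S,7S,8S,9R)-9-[(tert-butyldimethylsilyl)oxy]-5,6-epoxy-4-hydroxygermacra-1(10),11(13)-dien-12,8-olid-14-oate | O1[C@H]2[C@H]3[C@H](OC(=O)C3=C)[C@H](O[Si](C)(C)C(C)(C)C)/C(C(=O)OC)=C\CC[C@@](C)(O)[C@@H]12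
F4 | step 13 | dimethyl (1(10)E,4R,5S,6S,7S,8S,9R)-9-[(tert-butyldimethylsilyl)oxy]-4,5,6-trihydroxy-8-[(triethylsilyl)oxy]germacra-1(10),11(13)-diene-12,14-dioate | O[C@H]1[C@H](C(=C)C(=O)OC)[C@H](O[Si](CC)(CC)CC)[C@H](O[Si](C)(C)C(C)(C)C)/C(C(=O)OC)=C\CC[C@@](C)(O)[C@H]1O
F5 | step 13 | methyl (1(10)E,4R,5S,6S,7S,8S,9R)-9-[(tert-butyldimethylsilyl)oxy]-4,5-dihydroxy-8-[(triethylsilyl)oxy]germacra-1(10),11(13)-dien-12,6-olid-14-oate | C=C1C(=O)O[C@H]2[C@H]1[C@H](O[Si](CC)(CC)CC)[C@H](O[Si](C)(C)C(C)(C)C)/C(C(=O)OC)=C\CC[C@@](C)(O)[C@H]2O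
F6 | step 13 | methyl (1(10)E,4R,5S,6S,7S,8S,9R)-9-[(tert-butyldimethylsilyl)oxy]-4-hydroxy-5-[(methanesulfonyl)oxy]-8-[(triethylsilyl)oxy]germacra-1(10),11(13)-dien-12,6-olid-14-oate | C=C1C(=O)O[C@H]2[C@H]1[C@H](O[Si](CC)(CC)CC)[C@H](O[Si](C)(C)C(C)(C)C)/C(C(=O)OC)=C\CC[C@@](C)(O)[C@H]2OS(C)(=O)=O
F7 | step 9 | methyl (2E)-2-[(4,4,5,5-tetramethyl-1,3,2-dioxaborolan-2-yl)methyl]penta-2,4-dienoate | COC(=O)/C(CB1OC(C)(C)C(C)(C)O1)=C/C=C
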